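Atom numbering used for the target: ring A is C1 (CMe2), C2 (C=O), C3=C4, C5 (C(OH)Me), C6 (CH); the chain is C7 (CH2), C8 (C=O), C9(Me)=C10 (CH) and C11 (CH2O-decanoyl).

Assumption: (R)-α-campholenic aldehyde 1 is bought in high enantiomeric purity, and its single stereocentre becomes C6 without ever being broken.

## Analysis of the target

The target has one carbocycle, the cyclohex-2-enone ring A, with a geminal dimethyl carbon (C1), a ketone (C2), an enone alkene (C3=C4), a methyl-bearing tertiary carbinol (C5) and a methine (C6) that carries a five-carbon chain ending in a decanoate ester. There are two stereocentres, C5 (S) and C6 (R), on neighbouring ring atoms, with the C5 hydroxyl and the C7 arm on the same face of the ring. The C9=C10 alkene is Z, so the C8 carbonyl and C11 are cis. C6 lies between two fully substituted carbons (C1 and C5), so any bond made to it late would be hindered, and C5 is a tertiary alcohol whose configuration cannot be corrected by oxidation and reduction. The sensitive groups are the Z-configured γ-acyloxy enone (isomerisation, loss of the ester), the primary allylic ester (base) and the 1,4-relationship between the C5 oxygen and C8, which closes to a five-membered hemiketal or, at the aldehyde stage, to a lactol. The strategy rests on one observation: C6, its C7–C8 arm and the adjacent quaternary C1 are the stereocentre, the acetaldehyde arm and the gem-dimethyl carbon of α-campholenic aldehyde. The two alkene carbons of that cyclopentene are C2 and C4 and its vinylic methyl is C3, so cleaving the alkene and re-joining through the methyl carbon expands the five-membered ring into ring A.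

## Retrosynthetic reasoning

Target 19 is taken back to its C5 triethylsilyl ether 18. The cap is there for one reason: once C8 is an aldehyde, a free cis C5 hydroxyl would tie it up as a cyclic hemiacetal, a poor electrophile. The oxygen is therefore masked from 9 onwards and released last, under conditions the ester and both enones tolerate.

The C8–C9 bond is cut next: 18 comes from carbinol 17 by oxidation, and 17 from aldehyde 10 and alkenyl iodide 15. This cut separates the stereochemically defined ring half from a four-carbon unit whose Z geometry and ester are already in place. The alternative cut through C9=C10 by olefination would have to deliver the less favoured alkene geometry. The forward reaction must add an alkenyl metal to the aldehyde only, leaving the ring enone and the ester alone and keeping the alkene geometry. A chromium-mediated coupling through alkenylchromium 16 meets these demands. The configuration of the new carbinol does not matter, because it is oxidised away.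

Iodide 15 is the decanoate of iodo alcohol 13 and acid chloride 14. Alcohol 13 comes from alkynol 11 by hydroxyl-directed trans-hydroalumination through aluminate 12 and iodination, which fixes iodine cis to the CH2O group.

Aldehyde 10 is the unmasked form of acetal 9, and 9 is the silyl ether of hydroxy enone 8. C8 is thus carried at the aldehyde oxidation level from the first step and needs no redox adjustment.

The key disconnection opens ring A of 8 at C3–C4. A retro-aldol condensation through aldol 7 gives keto aldehyde 6, whose two carbonyl carbons C2 and C4 are then re-joined, through ozonide 5, as the alkene of cyclopentenol 4. Cutting here is attractive because the forward aldol has only one possible course: C1 and C5 carry no hydrogen, so the methyl carbon C3 is the only nucleophile and the aldehyde C4 the only sensible electrophile. The enone therefore lands between C2 and C4 automatically, and no stereocentre is at risk.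

Cyclopentenol 4 is simplified by removing the C5 methyl group, giving enone 3. The forward addition of a methyl organometallic to the flat five-membered enone is steered by the neighbouring C6 arm and sets C5. Enone 3 comes from alkene 2 by oxidation of the one ring CH2 that is allylic, and 2 is the dimethyl acetal of the terpene aldehyde 1, which supplies C6, C1 with its two methyl groups, C2, C3, C4, C5, C7 and C8.

## Alternatives that were turned down

Alternative 1: Both ring C–O bonds (C5–O and C2–O) are disconnected together, taking acetoxy lactone A2 back to the dienyl acetic acid A1. In the forward step, catalytic Pd(OAc)2 (divalent palladium) with a quinone re-oxidant in acetic acid would let the carboxylate of A1 attack the coordinated diene at C5, closing the cis-fused lactone. Acetate would then open the resulting π-allyl complex at C2, leaving C3=C4. In its favour, one catalytic step makes the C5–O bond with the ring fusion enforced by the tether, and puts oxygen at C2 and the alkene in the right place. Against it, A1 is not a chiral-pool compound: its only stereocentre, C6, has to be made enantioselectively and sits next to a cyclohexadiene that can scramble by 1,5-hydrogen shifts. Acetate must also enter at C2, the π-allyl terminus next to the quaternary C1, where attack at C4 is sterically easier. The C2 stereocentre that results is then discarded by hydrolysis and oxidation to the ketone, and the lactone carbonyl of A2 still has to be reduced to the aldehyde level. On the C5/C6 relationship this route is stronger, because a tether is more certain than a facial preference. The chosen strategy instead takes C6 from a terpene at no cost, installs C2 directly as the ketone, and needs fewer operations after the key step.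

Alternative 2: The C1–C6 bond is disconnected by a retro-Michael reaction, taking keto lactone A4 back to the butenolide ketone A3, which derives from linalool of matching configuration. In the forward step, KOt-Bu would generate the more substituted enolate of the isopropyl ketone of A3, and its carbon C1 would add to the butenolide β-carbon C6 in a 6-exo-trig closure. In its favour, C5, the centre that is hardest to make, comes from the chiral pool, the cis ring fusion is enforced, and the other enolate could only close a four-membered ring, so it is unproductive. Against it, the new bond joins a quaternary carbon to a carbon that already neighbours the quaternary C5, which is congested, and the addition is reversible. A4 also lacks the C3=C4 alkene, so a later ketone dehydrogenation is needed, and A3 itself takes several steps from linalool (alkene cleavage, isopropyl ketone, butenolide ring). This alternative is stronger on C5, which is fixed from the start. The chosen strategy fixes C6 from the pool instead, sets C5 on a flat five-membered enone with one face blocked, forms no hindered C–C bond and arrives with the enone already in place.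

Alternative 3: The C6–C7 bond is disconnected, taking bicyclic lactone ester A6 back to the achiral quinol malonate A5. In the forward step, a cinchona-derived thiourea–amine catalyst would deprotonate the malonate of A5 and direct its carbon C7 onto C6 of one of the two enantiotopic enone arms, closing the cis-fused γ-lactone. In its favour, this is asymmetric catalysis from a cheap achiral dienone, sets both stereocentres in one step with the cis relationship enforced, and gives access to either enantiomer. On stereocentre economy it is stronger than the chosen strategy. Against it, A6 has no gem-dimethyl group at C1. It would have to be introduced by double alkylation next to C6 under strong base, after decarboxylation, because the malonate-type C7–H is more acidic than the C1–H. The C1 enolate can also expel C7 in a retro-Michael reaction, which would erode the enantiomeric purity. The lactone of A6 must also be reduced before the side chain is attached. The chosen strategy draws its chirality from a terpene and not from a catalyst, but it carries the gem-dimethyl group from the first step and needs only functional-group changes after the ring is made.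

Key step: step 4

## Route

Step 1
Reactants: 1 (R)-α-campholenic aldehyde, 2-[(1R)-2,2,3-trimethylcyclopent-3-en-1-yl]acetaldehyde
Product: 2 (4R)-4-(2,2-dimethoxyethyl)-1,5,5-trimethylcyclopent-1-ene
Conditions: HC(OMe)3, MeOH, PPTS (cat.), rt
Reagents that add atoms: trimethyl orthoformate, COC(OC)OC; methanol, CO
Why: Acid-catalysed acetalisation with the orthoester as dehydrating agent; the stereocentre is β to the aldehyde and cannot epimerise, and the weak acid leaves the trisubstituted alkene alone.

Step 2
Reactants: 2 (4R)-4-(2,2-dimethoxyethyl)-1,5,5-trimethylcyclopent-1-ene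
Product: 3 (5R)-5-(2,2-dimethoxyethyl)-3,4,4-trimethylcyclopent-2-en-1-one
Conditions: CrO3, 3,5-dimethylpyrazole, CH2Cl2, −20 °C
Reagents that add atoms: chromium trioxide, O=[Cr](=O)=O
Why: Allylic oxidation with the CrO3–3,5-dimethylpyrazole complex (hexavalent chromium) turns the only allylic ring CH2 into the enone carbonyl; the other allylic positions are a quaternary carbon and a less reactive vinylic methyl group. The stereocentre becomes α to the new ketone, so the cold, non-basic medium is what keeps it from enolising.

Step 3
Reactants: 3 (5R)-5-(2,2-dimethoxyethyl)-3,4,4-trimethylcyclopent-2-en-1-one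
Product: 4 (1S,5R)-5-(2,2-dimethoxyethyl)-1,3,4,4-tetramethylcyclopent-2-en-1-ol, hydroxyl cis to the side chain
Conditions: MeLi, CeCl3, THF, −78 °C; aq. NaHCO3
Reagents that add atoms: methyllithium, [Li]C
Why: 1,2-Addition of methylcerium dichloride to the enone (organocerium carbonyl addition); the weakly basic reagent neither enolises the α-stereocentre nor adds in conjugate fashion. The nearly flat cyclopentenone is attacked on the face opposite the adjacent 2,2-dimethoxyethyl arm, so the new methyl group is trans and the hydroxyl cis to that arm, which is the C5/C6 relationship of the target. The tertiary allylic alcohol is acid-sensitive and is worked up and carried on under neutral or slightly basic conditions.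

Step 4
Reactants: 4 (1S,5R)-5-(2,2-dimethoxyethyl)-1,3,4,4-tetramethylcyclopent-2-en-1-ol
Product: 8 (4S,5R)-5-(2,2-dimethoxyethyl)-4-hydroxy-4,6,6-trimethylcyclohex-2-en-1-one, via secondary ozonide 5 (not isolated), via keto aldehyde 6 (not isolated), via aldol adduct 7 (not isolated)
Conditions: O3, CH2Cl2, −78 °C; Me2S, −78 °C → rt; then piperidine, AcOH, toluene, 60 °C
Reagents that add atoms: ozone, [O-][O+]=O
Why: Ozone adds to the only alkene of 4 and the primary adduct rearranges (Criegee mechanism) to ozonide 5, which Me2S reduces to keto aldehyde 6, a methyl ketone on the quaternary C1 and an α-hydroxy aldehyde on the quaternary C5. Piperidinium acetate then enolises the ketone (as enol or enamine), which is possible only toward the methyl carbon C3, and this carbon adds to the non-enolisable aldehyde C4 to give aldol 7; loss of water by an E1cB pathway gives enone 8. The closest known reaction type is the ozonolysis of 1-methylcyclopentenes to 5-oxohexanals followed by amine- or base-mediated aldol cyclodehydration to cyclohex-2-enones. Ring A closes in the 6-(enolendo)-exo-trig mode, which is favoured, while closures from any other carbon would give four-membered rings and are not available. No stereocentre is created that survives: the carbinol carbon of 7 becomes the sp2 carbon C4, C5 is fully substituted and C6 is β to both carbonyl groups, so the configuration set in steps 1 to 3 is carried through unchanged. The selectivity required is chemoselectivity only: ozone must consume the electron-rich trisubstituted alkene before it attacks the acetal C–H bond, which the low temperature and stopping at the end point secure, and the aldol has a single nucleophile and a single electrophile because of the two quaternary α-carbons. The buffered amine salt is too weak an acid to ionise the acetal or to close the C5 hydroxyl onto it.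

Step 5
Reactants: 8 (4S,5R)-5-(2,2-dimethoxyethyl)-4-hydroxy-4,6,6-trimethylcyclohex-2-en-1-one
Product: 9 (4S,5R)-5-(2,2-dimethoxyethyl)-4,6,6-trimethyl-4-[(triethylsilyl)oxy]cyclohex-2-en-1-one
Conditions: TESOTf (1.2 equiv), 2,6-lutidine, CH2Cl2, −78 °C
Reagents that add atoms: triethylsilyl trifluoromethanesulfonate, CC[Si](CC)(CC)OS(=O)(=O)C(F)(F)F
Why: Silylation of a tertiary alcohol with a silyl triflate and a hindered pyridine base; the enone has no enolisable position (C1 and C5 are fully substituted), and low temperature with a near-stoichiometric amount of triflate keeps the dimethyl acetal from being activated. The cap prevents the C5 oxygen from closing onto C8 once the aldehyde is released.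

Step 6
Reactants: 9 (4S,5R)-5-(2,2-dimethoxyethyl)-4,6,6-trimethyl-4-[(triethylsilyl)oxy]cyclohex-2-en-1-one
Product: 10 2-[(1R,2S)-2,6,6-trimethyl-5-oxo-2-[(triethylsilyl)oxy]cyclohex-3-en-1-yl]acetaldehyde
Conditions: SiO2, 10% aq. (CO2H)2, CH2Cl2, rt
Reagents that add atoms: water, O
Why: Mild heterogeneous acid hydrolysis of a dimethyl acetal; a hindered tertiary triethylsilyl ether tolerates wet silica with oxalic acid, and the silyloxy group γ to the enone is slow to ionise because the allylic cation would be destabilised by the carbonyl group. C6 is β to the new aldehyde and is not at risk.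

Step 7
Reactants: 11 but-2-yn-1-ol
Product: 13 (Z)-3-iodobut-2-en-1-ol, via cyclic alkenylaluminate 12 (not isolated)
Conditions: NaAlH2(OCH2CH2OMe)2, THF, 0 °C → rt; then I2, THF, −78 → 0 °C
Reagents that add atoms: iodine, II
Why: Hydroxyl-directed trans-hydroalumination of a propargylic alcohol: the alkoxyaluminium hydride delivers hydride to C2 and leaves aluminium on C3 in the five-membered chelate 12. Iodinolysis of the C–Al bond proceeds with retention, so iodine ends cis to the CH2OH group (Z).

Step 8
Reactants: 13 (Z)-3-iodobut-2-en-1-ol; 14 decanoyl chloride
Product: 15 (Z)-3-iodobut-2-en-1-yl decanoate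
Conditions: Et3N, DMAP (cat.), CH2Cl2, 0 °C
Reagents that add atoms: none
Why: Acylation of a primary allylic alcohol with an acid chloride under nucleophilic catalysis; the alkenyl iodide and its geometry are untouched.

Step 9
Reactants: 10 2-[(1R,2S)-2,6,6-trimethyl-5-oxo-2-[(triethylsilyl)oxy]cyclohex-3-en-1-yl]acetaldehyde; 15 (Z)-3-iodobut-2-en-1-yl decanoate
Product: 17 (2Z)-4-hydroxy-3-methyl-5-[(1R,2S)-2,6,6-trimethyl-5-oxo-2-[(triethylsilyl)oxy]cyclohex-3-en-1-yl]pent-2-en-1-yl decanoate (both C4 epimers), via alkenylchromium dichloride 16 (not isolated)
Conditions: CrCl2 (excess), NiCl2 (cat.), DMSO, rt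
Reagents that add atoms: none
Why: Nozaki–Hiyama–Kishi coupling: NiCl2 is reduced by CrCl2 to zerovalent nickel, which inserts into the C–I bond, and transmetalation to trivalent chromium gives 16 with retention of the alkene geometry. The alkenylchromium reagent adds to aldehydes and ignores the ring enone and the ester; the new carbinol centre forms without control and is removed in step 10.

Step 10
Reactants: 17 (2Z)-4-hydroxy-3-methyl-5-[(1R,2S)-2,6,6-trimethyl-5-oxo-2-[(triethylsilyl)oxy]cyclohex-3-en-1-yl]pent-2-en-1-yl decanoate
Product: 18 (2Z)-3-methyl-4-oxo-5-[(1R,2S)-2,6,6-trimethyl-5-oxo-2-[(triethylsilyl)oxy]cyclohex-3-en-1-yl]pent-2-en-1-yl decanoate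
Conditions: Dess–Martin periodinane, pyridine, CH2Cl2, 0 °C → rt
Reagents that add atoms: none
Why: Dess–Martin oxidation of the secondary allylic carbinol to the C8 ketone; the buffered, non-basic conditions leave the Z-alkene, the ester and the silyl ether alone.

Step 11
Reactants: 18 (2Z)-3-methyl-4-oxo-5-[(1R,2S)-2,6,6-trimethyl-5-oxo-2-[(triethylsilyl)oxy]cyclohex-3-en-1-yl]pent-2-en-1-yl decanoate
Product: 19 (2Z)-5-[(1R,2S)-2-hydroxy-2,6,6-trimethyl-5-oxocyclohex-3-en-1-yl]-3-methyl-4-oxopent-2-en-1-yl decanoate (target CNP0241324.1)
Conditions: HF·pyridine, pyridine, THF, 0 °C → rt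
Reagents that add atoms: none
Why: Cleavage of the Si–O bond with buffered HF·pyridine (fluoride-driven desilylation); esters, enones and the Z-alkene are stable to this reagent and no stereocentre is touched.

## Compound list

1 | (R)-α-campholenic aldehyde, 2-[(1R)-2,2,3-trimethylcyclopent-3-en-1-yl]acetaldehyde | O=CC[C@H]1CC=C(C)C1(C)C | starting material
2 | (4R)-4-(2,2-dimethoxyethyl)-1,5,5-trimethylcyclopent-1-ene | COC(OC)C[C@H]1CC=C(C)C1(C)C | intermediate
3 | (5R)-5-(2,2-dimethoxyethyl)-3,4,4-trimethylcyclopent-2-en-1-one | COC(OC)C[C@@H]1C(C)(C)C(C)=CC1=O | intermediate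
4 | (1S,5R)-5-(2,2-dimethoxyethyl)-1,3,4,4-tetramethylcyclopent-2-en-1-ol (hydroxyl cis to the side chain) | COC(OC)C[C@@H]1C(C)(C)C(C)=C[C@]1(C)O | intermediate
5 | secondary ozonide of 4, 3-(2,2-dimethoxyethyl)-2,4,4,5-tetramethyl-6,7,8-trioxabicyclo[3.2.1]octan-2-ol (carbinol and side-chain carbons as in 4, bridgeheads unassigned) | COC(OC)C[C@@H]1C(C)(C)C2(C)OOC(O2)[C@]1(C)O | intermediate (not isolated)
6 | (2R,3R)-3-(2,2-dimethoxyethyl)-2-hydroxy-2,4,4-trimethyl-5-oxohexanal | COC(OC)C[C@@H]([C@@](C)(O)C=O)C(C)(C)C(C)=O | intermediate (not isolated)
7 | (4R,5R)-5-(2,2-dimethoxyethyl)-3,4-dihydroxy-4,6,6-trimethylcyclohexan-1-one (both C3 epimers) | COC(OC)C[C@@H]1C(C)(C)C(=O)CC(O)[C@]1(C)O | intermediate (not isolated)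
8 | (4S,5R)-5-(2,2-dimethoxyethyl)-4-hydroxy-4,6,6-trimethylcyclohex-2-en-1-one | COC(OC)C[C@@H]1C(C)(C)C(=O)C=C[C@]1(C)O | intermediate
9 | (4S,5R)-5-(2,2-dimethoxyethyl)-4,6,6-trimethyl-4-[(triethylsilyl)oxy]cyclohex-2-en-1-one | COC(OC)C[C@@H]1C(C)(C)C(=O)C=C[C@]1(C)O[Si](CC)(CC)CC | intermediate
10 | 2-[(1R,2S)-2,6,6-trimethyl-5-oxo-2-[(triethylsilyl)oxy]cyclohex-3-en-1-yl]acetaldehyde | O=CC[C@@H]1C(C)(C)C(=O)C=C[C@]1(C)O[Si](CC)(CC)CC | intermediate
11 | but-2-yn-1-ol | CC#CCO | starting material
12 | sodium 2,2-bis(2-methoxyethoxy)-3-methyl-2,5-dihydro-1,2-oxaaluminol-2-uide (ring O1–Al2–C3(Me)=C4–C5H2) | CC1=CCO[Al-]1(OCCOC)OCCOC.[Na+] | intermediate (not isolated)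
13 | (Z)-3-iodobut-2-en-1-ol | C/C(I)=C/CO | intermediate
14 | decanoyl chloride | CCCCCCCCCC(Cl)=O | starting material
15 | (Z)-3-iodobut-2-en-1-yl decanoate | CCCCCCCCCC(=O)OC/C=C(/C)I | intermediate
16 | [(2Z)-4-(decanoyloxy)but-2-en-2-yl]chromium dichloride (trivalent chromium) | CCCCCCCCCC(=O)OC/C=C(/C)[Cr](Cl)Cl | intermediate (not isolated)
17 | (2Z)-4-hydroxy-3-methyl-5-[(1R,2S)-2,6,6-trimethyl-5-oxo-2-[(triethylsilyl)oxy]cyclohex-3-en-1-yl]pent-2-en-1-yl decanoate (both C4 epimers) | CCCCCCCCCC(=O)OC/C=C(/C)C(O)C[C@@H]1C(C)(C)C(=O)C=C[C@]1(C)O[Si](CC)(CC)CC | intermediate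
18 | (2Z)-3-methyl-4-oxo-5-[(1R,2S)-2,6,6-trimethyl-5-oxo-2-[(triethylsilyl)oxy]cyclohex-3-en-1-yl]pent-2-en-1-yl decanoate | CCCCCCCCCC(=O)OC/C=C(/C)C(=O)C[C@@H]1C(C)(C)C(=O)C=C[C@]1(C)O[Si](CC)(CC)CC | intermediate
19 | (2Z)-5-[(1R,2S)-2-hydroxy-2,6,6-trimethyl-5-oxocyclohex-3-en-1-yl]-3-methyl-4-oxopent-2-en-1-yl decanoate | CCCCCCCCCC(=O)OC/C=C(/C)C(=O)C[C@@H]1C(C)(C)C(=O)C=C[C@]1(C)O | target

## Step count and least certain steps

Total step count: 11. Longest linear sequence: 9 steps (steps 1 to 6, then 9, 10 and 11); steps 7 and 8 make the side-chain iodide.

**Step 4 (key step).** Three things can go wrong: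
- Ozone may go on to oxidise the acetal C–H bond if the end point is overrun.
- In the condensation, enolisation of a methyl ketone flanked by a quaternary carbon may be slow. The free α-hydroxy aldehyde could then undergo a 1,2-shift (α-ketol rearrangement) or associate with itself before the ring closes.
- The C5 hydroxyl may close onto the acetal if the medium becomes too acidic.

The fallback removes the free hydroxy aldehyde and changes the ring-closing mechanism. Alcohol 4 would be silylated (TESOTf, 2,6-lutidine, −78 °C) to triethyl{[(1S,5R)-5-(2,2-dimethoxyethyl)-1,3,4,4-tetramethylcyclopent-2-en-1-yl]oxy}silane F1. Ozonolysis with Me2S reduction would give the silyloxy keto aldehyde (2R,3R)-3-(2,2-dimethoxyethyl)-2,4,4-trimethyl-5-oxo-2-[(triethylsilyl)oxy]hexanal F2. Ring closure would then use the preformed methyl enolate (KOt-Bu, THF/t-BuOH, 0 °C; irreversible aldol addition and E1cB loss of water). This returns to the route at 9, so step 5 falls away. If the silyl group migrated to the aldolate oxygen and left in the elimination, the product would be 8 itself.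

**Step 2.** The oxidation may stall or run past the enone, the vinylic methyl group may be attacked in competition, and the α-stereocentre of 3 may partly racemise by enolisation during a long reaction or on basic supports. The fallback reaches 3 by a different mechanism. A singlet-oxygen ene reaction of 2 (O2, hν, tetraphenylporphyrin, CH2Cl2, 0 °C) can abstract hydrogen only from the ring CH2 or the methyl group, and is expected to give mainly the tertiary allylic hydroperoxide (5S)-5-(2,2-dimethoxyethyl)-3-hydroperoxy-3,4,4-trimethylcyclopent-1-ene F3. Reduction with PPh3 would give the tertiary allylic alcohol (4S)-4-(2,2-dimethoxyethyl)-1,5,5-trimethylcyclopent-2-en-1-ol F4. Oxidative 1,3-transposition with pyridinium chlorochromate, C5H5NH[CrO3Cl], buffered with NaOAc, would then give 3.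

**Step 6 (and step 5 before it).** The most likely failure is neighbouring-group participation: the C5 silyl ether oxygen captures the oxocarbenium ion at C8, the silyl group is lost and the lactol forms. The same ring closure could start in step 5 if the silyl triflate activated the acetal before the hydroxyl was capped. The fallback accepts the lactol and drops the protecting group. Compound 8 would be hydrolysed with aqueous acid to the lactol (3aR,7aS)-2-hydroxy-4,4,7a-trimethyl-2,3,3a,7a-tetrahydro-1-benzofuran-5(4H)-one F5. F5 would be coupled directly with 15 under the step-9 conditions with a larger excess of CrCl2 and iodide. This relies on the alkenylchromium reagent intercepting the open hydroxy aldehyde tautomer, as organochromium reagents do in chromium-mediated olefinations of lactols. The product would be the diol (2Z)-4-hydroxy-5-[(1R,2S)-2-hydroxy-2,6,6-trimethyl-5-oxocyclohex-3-en-1-yl]-3-methylpent-2-en-1-yl decanoate F6. Dess–Martin oxidation, which leaves the tertiary alcohol alone, would then give 19 directly.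

**Step 9.** Zerovalent nickel may ionise the allylic ester of 15 (π-allyl formation with loss of decanoate), or the coupling may be slow enough that the alkenylmetal is simply protonated; some loss of Z geometry is also conceivable. The fallback takes the ester out of the coupling. The free iodo alcohol 13 would be coupled with 10 under the same chromium/nickel conditions to give the diol (4S,5R)-5-[(3Z)-2,5-dihydroxy-3-methylpent-3-en-1-yl]-4,6,6-trimethyl-4-[(triethylsilyl)oxy]cyclohex-2-en-1-one F7. Its primary hydroxyl would then be acylated selectively with 14 (2,4,6-collidine, CH2Cl2, −78 °C), returning to the route at 17.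

## Further compounds

F1 | step 4 | triethyl{[(1S,5R)-5-(2,2-dimethoxyethyl)-1,3,4,4-tetramethylcyclopent-2-en-1-yl]oxy}silane | COC(OC)C[C@@H]1C(C)(C)C(C)=C[C@]1(C)O[Si](CC)(CC)CC
F2 | step 4 | (2R,3R)-3-(2,2-dimethoxyethyl)-2,4,4-trimethyl-5-oxo-2-[(triethylsilyl)oxy]hexanal | COC(OC)C[C@@H]([C@@](C)(O[Si](CC)(CC)CC)C=O)C(C)(C)C(C)=O
F3 | step 2 | (5S)-5-(2,2-dimethoxyethyl)-3-hydroperoxy-3,4,4-trimethylcyclopent-1-ene (both C3 epimers) | COC(OC)C[C@H]1C=CC(C)(OO)C1(C)C
F4 | step 2 | (4S)-4-(2,2-dimethoxyethyl)-1,5,5-trimethylcyclopent-2-en-1-ol (both C1 epimers) | COC(OC)C[C@H]1C=CC(C)(O)C1(C)C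
F5 | step 6 | (3aR,7aS)-2-hydroxy-4,4,7a-trimethyl-2,3,3a,7a-tetrahydro-1-benzofuran-5(4H)-one (both C2 epimers) | OC1C[C@@H]2C(C)(C)C(=O)C=C[C@]2(C)O1
F6 | step 6 | (2Z)-4-hydroxy-5-[(1R,2S)-2-hydroxy-2,6,6-trimethyl-5-oxocyclohex-3-en-1-yl]-3-methylpent-2-en-1-yl decanoate (both C4 epimers) | CCCCCCCCCC(=O)OC/C=C(/C)C(O)C[C@@H]1C(C)(C)C(=O)C=C[C@]1(C)O
F7 | step 9 | (4S,5R)-5-[(3Z)-2,5-dihydroxy-3-methylpent-3-en-1-yl]-4,6,6-trimethyl-4-[(triethylsilyl)oxy]cyclohex-2-en-1-one (both carbinol epimers) | OC/C=C(/C)C(O)C[C@@H]1C(C)(C)C(=O)C=C[C@]1(C)O[Si](CC)(CC)CC
A1 | alternative 1 | (S)-2-(2,6,6-trimethylcyclohexa-2,4-dien-1-yl)acetic acid | OC(=O)C[C@@H]1C(C)(C)C=CC=C1C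
A2 | alternative 1 | 5-acetoxy-4,4,7a-trimethyl-3a,4,5,7a-tetrahydrobenzofuran-2(3H)-one, cis-fused, acetate trans to the lactone oxygen | O=C1C[C@@H]2C(C)(C)[C@@H](OC(C)=O)C=C[C@]2(C)O1
A3 | alternative 2 | (S)-5-methyl-5-(4-methyl-3-oxopentyl)furan-2(5H)-one | CC(C)C(=O)CC[C@@]1(C)C=CC(=O)O1
A4 | alternative 2 | 4,4,7a-trimethylhexahydrobenzofuran-2,5-dione, cis-fused | O=C1C[C@@H]2C(C)(C)C(=O)CC[C@]2(C)O1
A5 | alternative 3 | methyl (1-methyl-4-oxocyclohexa-2,5-dien-1-yl) malonate | COC(=O)CC(=O)OC1(C)C=CC(=O)C=C1
A6 | alternative 3 | methyl 7a-methyl-2,5-dioxo-2,3,3a,4,5,7a-hexahydrobenzofuran-3-carboxylate, cis-fused, ester exo | COC(=O)[C@@H]1C(=O)O[C@@]2(C)C=CC(=O)C[C@@H]12
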